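The substrate left in the elm run at 4.2 h was 88.4 mM, and I held that leftover against a plain second-order step. Around c_target 21.2 mM, the early readings give an apparent constant, rate over c_substrate times c_reagent, of 0.652 /M/h. Carried forward unchanged, that constant leaves 165 mM, and the elm run left less than that.

| setting | elm | ash | maple | oak |
|---|---|---|---|---|
| substrate | 300 mM | 180 mM | 300 mM | 300 mM |
| reagent | 300 mM | 180 mM | 150 mM | 65.0 mM |
| time |  |  |  | 4.2 h |

| run | time / h | [target] / mM |
|---|---|---|
| elm run | 0.24 | 9.1 |
| elm run | 0.72 | 33.4 |
| elm run | 1.4 | 74.0 |
| elm run | 2.2 | 130.0 |
| elm run | 3.1 | 175.7 |
| elm run | 4.2 | 211.6 |
| ash run | 0.24 | 2.8 |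
| ash run | 0.72 | 9.9 |
| ash run | 1.4 | 18.7 |
| ash run | 2.2 | 32.5 |
| ash run | 3.1 | 47.5 |
| ash run | 4.2 | 67.8 |
| maple run | 0.24 | 5.0 |
| maple run | 0.72 | 12.9 |
| maple run | 1.4 | 31.0 |
| maple run | 2.2 | 48.9 |
| maple run | 3.1 | 71.4 |
| maple run | 4.2 | 94.2 |

(each reading ± 0.9 mM)

1. the power of [substrate] that the first rate follows, about the charge of the elm run; measure it at two percent of substrate made into target (one fixed amount of target, the same in the runs compared)
2. the power of [reagent] that the first rate follows, about the charge of the elm run; measure it at two percent of substrate made into target
3. the ash run starts with 120 mM less of substrate and of reagent than the elm run, and with no target. Compared where both hold the same amount of substrate, once fifteen percent of what the ash run was charged with has turned into target, is the ash run faster, slower or alike (within a tenth)?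
4. target in the oak run at 4.2 h, as a share of the substrate charged
5. which of these the readings show (nothing beyond the main steps / the product binds the second partner / the second partner pairs with itself / the substrate is lost by itself / the product speeds the reaction)

- Overall: substrate + reagent -> target.
- Constant volume, constant temperature.
- "The second partner" is reagent.
- An order is taken over about fifteen percent of the charge, up and down.

Around c_target 102 mM, the same elm run gives 1.79 /M/h, so I drew a straight line of the constant against c_target. That line gives 25.1 mM as the take-over level, the c_target at which the step helped by target (autocatalysis) runs as fast as the plain step, and a plain constant of 0.353 /M/h, both as readings with their scatter.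

I then built the oak run one process at a time. Reagent is the limiting reagent there, so I began with the plain step and c_substrate held at its charge, a pseudo-first-order decay of reagent, which gave 23.3 mM at 4.2 h. That figure stands 1.80 mM below the take-over level, so in this reckoning the plain step does not bring the oak run to that level by the time asked. Multiplying the rate by one plus c_target over the take-over level raised the figure to 34.0 mM. Letting substrate fall, with its mean 283 mM in place of the charge, lowered it to 32.1 mM, which is 10.7 % of the substrate charged.

The forecast gave orders of 1 and 1, the ash run slower, 10.9 % for the oak run, which is a little above my figure, and the product speeds the reaction, on the ground that “all three runs fall on the same line, so the product speeds the reaction”.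

    substrate + reagent → target + by-product (0.3596 /M/h)
    substrate + reagent + target → 2 target (13.39 /M²/h)

The oak run gave 10.7 %, which is 32.1 mM of target, above the take-over level, with orders of 1.0 and 1.0, the ash run slower, and the product speeds the reaction. The fit in which the product binds the substrate left residuals of 20 in units of the scatter and put the oak run at 14.7 %. At equal substrate the ash run holds 27.0 mM of target and the elm run 147 mM, so the take-over level gives a rate ratio of 0.303, and the ash run stood at 0.31 of the elm run.

The data stem from a simulated flask with constants of no real substance; scatter was added.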